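## Conventions

Ring atoms carry 2,3-dihydro-1-benzofuran numbering (O1, C2, C3, C3a, C4, C5, C6, C7, C7a). In the benzoate intermediates, benzoate C1, C2, C3 and C4 become benzofuran C5, C4, C3a and C7a.

## Analysis of the target

The target 18 is a retrochalcone built on a 2,3-dihydro-1-benzofuran. C4 carries a methoxy group, C5 carries an (E)-enone that ends in a 4-hydroxyphenyl ketone, and C2 carries a 2-hydroxypropan-2-yl group. C2 is the only stereocentre and is S. It lies far from every other functional group, so nothing in the molecule can relay its configuration, and it has to come from a catalyst or a chiral building block. The benzene ring is substituted on four adjacent carbons (C3a, C4, C5, C7a), so the regiochemistry of arene substitution is the second problem. The sensitive groups are the enone (Michael acceptor, radical acceptor, prone to E/Z isomerisation in light), the free phenol, and the tertiary alcohol next to the ring oxygen, which limits how much acid the last step can use. The strategy rests on one feature: C3 is a benzylic CH2 on C3a, and C3a sits between two oxygen-bearing carbons, C4 and C7a. A carbene-type carbon at C3 is therefore 1,5 to the O–CH2 hydrogens of an ether on the C7a oxygen. If that ether is a 2-oxy-2-methylpropyl ether, its CH2 is the future C2 with the carbinol carbon already attached. Forming C2–C3 by C–H alkylation then closes the ring and sets the stereocentre in one step.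

## Retrosynthetic reasoning

**Enone and protecting groups (18 ⇒ 17 ⇒ 13 + 15).** The phenol and the tertiary alcohol of 18 are unmasked last from 17, in one acidic operation. The enone is cut at its C=C bond. This gives aldehyde 13, which cannot enolise, and methyl ketone 15, which enolises at one site only, so a crossed aldol condensation via adduct 16 can give only one constitution, and the E geometry is the thermodynamic one. The enone is placed after the ring closure because a cobalt carbene radical adds readily to electron-poor alkenes. Ketone 15 is the protected form of commercial 14.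

**The C5 carbon (13 ⇒ 12 ⇒ 11).** The formyl group of 13 is carried through the key step as the methyl ester of 11. A free aldehyde at C5 would compete for the sulfonyl hydrazide 8 and would itself become a carbene source. The ester is inert to hydrazide, carbonate base and carbon radicals, and two routine redox steps via alcohol 12 return the aldehyde.

**Key disconnection, C2–C3 (11 ⇒ 9).** Cutting C2–C3 opens the dihydrofuran to an aryl alkyl ether whose benzylic carbon is at carbene oxidation level, i.e. tosylhydrazone 9 and its diazo form 10. This bond is chosen because it is the only ring bond whose formation creates the stereocentre without a pre-made chiral fragment. The forward reaction must abstract one hydrogen of the O–CH2 group, recombine the two carbon radicals inside a chiral cobalt porphyrin, and leave the neighbouring O–CH3 alone.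

**The arene (9 ⇒ 7 + 8 ⇒ 6 ⇒ 5 ⇒ 3 ⇒ 1 + 2).** Hydrazone 9 comes from aldehyde 7 and hydrazide 8. The silyl ether of 7 and the methyl ether of 6 are simple O-functionalisations of 5. The formyl carbon of 5 is cut from the ring at benzoate C3. In 3 that position is the only free ortho site of the only free phenol, so a phenol-directed formylation (via 4) has no regiochemical choice. Ether 3 comes from opening epoxide 2 with the more acidic, non-chelated 4-hydroxyl of the bulk resorcylate 1. The substitution pattern is thus built around a purchased benzene ring by three regiochemically unambiguous steps.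

## Alternatives that were turned down

**Alternative 1: the benzene ring by Diels–Alder reaction.**
- Disconnection: C4–C5 and C6–C7, i.e. the arene itself.
- Forward key step: [4+2] cycloaddition of the prenylated 1-methoxy-1,3-bis(silyloxy)diene A2 with methyl propiolate A3, then loss of methanol, gives the prenyl resorcylate A1.
- For: the polarisation of A2 fixes the regiochemistry, and the three adjacent substituents arrive together. The chemistry that must follow A1 (asymmetric epoxidation, then phenoxide opening of the epoxide) is better precedented for this hydroxyisopropyl dihydrobenzofuran motif than the C–H alkylation. On predictability of the stereocentre this alternative is stronger.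
- Against: the key step makes neither the heterocycle nor the stereocentre. It builds a benzene ring that the chosen route buys as 1. A2 is a moisture-sensitive diene that needs its own preparation. A1 has two phenols flanking the prenyl group; one must be methylated and the other cyclised, which costs protecting-group steps.
- Comparison: in place of the stronger precedent, the chosen route makes ring and stereocentre in one catalytic step and reaches its product 11 in six steps from 1.

**Alternative 2: palladium annulation of a cyclohexanedione, then aromatisation.**
- Disconnection: C3–C3a and O1–C2, with the arene at the cyclohexane-1,3-dione oxidation level.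
- Forward key step: cyclohexane-1,3-dione A5 and the isoprene-derived dicarbonate A6 undergo palladium-catalysed C-allylation, then enantioselective O-allylation through the second π-allyl complex, to give the bicyclic enone A4.
- For: like the chosen step it makes the heterocycle and the stereocentre catalytically from simple materials, and asymmetric allylic alkylation is the more mature technology. The phenol obtained after aromatisation could direct the C5 carbon to the correct ortho position.
- Against: A4 lacks the aromatic ring, the C5 carbon and the tertiary alcohol. Dehydrogenating a vinylogous ester beside an isopropenyl group and an allylic C2–O bond puts both the alkene and the stereocentre at risk, since that bond can re-ionise under palladium. The isopropenyl group then needs a separate Markovnikov hydration.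
- Comparison: the path from A4 to the target is clearly longer than the five steps from 11. The chosen key product is already aromatic, already carries the C5 carbon and already has the carbinol oxygen.

**Alternative 3: both rings by intramolecular pyridazine–alkyne cycloaddition.**
- Disconnection: C3a–C7a and C4–C5.
- Forward key step: the alkoxypyridazine A8, tethered to a methoxyalkyne, undergoes intramolecular [4+2] cycloaddition and loses N2 to give A7, the triethylsilyl analogue of 11.
- For: the tether fixes the arene regiochemistry, there is no competing ether C–H bond, and no enantioselective catalysis is needed in the key step because the stereocentre is carried in. On these points it is stronger than the chosen route.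
- Against: the stereocentre must be made beforehand in an acyclic homopropargylic ether by a separate asymmetric sequence. The methoxyalkyne is a fragile, non-commercial function that must survive the ether-forming step. An alkoxy-substituted pyridazine with an electron-rich ynol ether is a poorly matched pair for inverse-demand cycloaddition, so forcing temperatures are expected.
- Comparison: the precursor A8 costs many more steps than 9. The chosen route puts its whole risk into one step that is reached by five routine operations, with the stereocentre coming from a catalyst.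

Key step: step 6

## Route

Assumption: which antipode of the chiral amidoporphyrin ligand gives (S)-C2 with this substrate is settled in a first small-scale run; both antipodes are accessible, so the route does not depend on the answer.

**Step 1**
Reactants: 1 methyl 2,4-dihydroxybenzoate; 2 2,2-dimethyloxirane
Product: 3 methyl 2-hydroxy-4-(2-hydroxy-2-methylpropoxy)benzoate
Conditions: K2CO3 (0.5 equiv), 2 (3 equiv), DMF, 85 °C, sealed vessel
Reagents that add atoms: none
Why: Base-mediated epoxide opening by a phenoxide (Williamson-type etherification); the 4-hydroxyl is the more acidic and is not tied up in the hydrogen bond to the ester, and it attacks the unhindered CH2 of the epoxide, so the tertiary alcohol results.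

**Step 2**
Reactants: 3 methyl 2-hydroxy-4-(2-hydroxy-2-methylpropoxy)benzoate
Product: 5 methyl 3-formyl-2-hydroxy-4-(2-hydroxy-2-methylpropoxy)benzoate, via hydroxymethyl phenol 4 (not isolated)
Conditions: MgCl2 (3 equiv), Et3N (5 equiv), (CH2O)n (8 equiv), MeCN, reflux; then 1 M HCl
Reagents that add atoms: paraformaldehyde (as formaldehyde), C=O
Why: Casnati–Skattebøl magnesium-mediated ortho-formylation; the magnesium phenoxide delivers formaldehyde to its only free ortho position (benzoate C3, also activated by the C4 alkoxy group) to give 4, which a second formaldehyde oxidises by hydride transfer to the aldehyde.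

**Step 3**
Reactants: 5 methyl 3-formyl-2-hydroxy-4-(2-hydroxy-2-methylpropoxy)benzoate
Product: 6 methyl 3-formyl-4-(2-hydroxy-2-methylpropoxy)-2-methoxybenzoate
Conditions: MeI (3 equiv), K2CO3, DMF, rt → 40 °C
Reagents that add atoms: iodomethane, CI
Why: Williamson O-methylation; the phenol between two carbonyl groups is acidic enough for carbonate, and the tertiary alcohol is not deprotonated and stays free.

**Step 4**
Reactants: 6 methyl 3-formyl-4-(2-hydroxy-2-methylpropoxy)-2-methoxybenzoate
Product: 7 methyl 3-formyl-2-methoxy-4-[2-methyl-2-(trimethylsilyloxy)propoxy]benzoate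
Conditions: TMSCl, imidazole, DMF, 0 °C → rt
Reagents that add atoms: chlorotrimethylsilane, C[Si](C)(C)Cl
Why: Silyl ether formation; the smallest silyl group goes onto the tertiary alcohol under imidazole catalysis, and the aromatic aldehyde has no enolisable position; the ether keeps the hydroxyl away from the cobalt centre in step 6 at the lowest steric cost beside the reacting CH2.

**Step 5**
Reactants: 7 methyl 3-formyl-2-methoxy-4-[2-methyl-2-(trimethylsilyloxy)propoxy]benzoate; 8 4-methylbenzenesulfonohydrazide
Product: 9 methyl 2-methoxy-4-[2-methyl-2-(trimethylsilyloxy)propoxy]-3-{(E)-[2-(4-methylbenzenesulfonyl)hydrazinylidene]methyl}benzoate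
Conditions: 8 (1.05 equiv), THF, 4 Å MS, rt → 40 °C
Reagents that add atoms: none
Why: Condensation of an aldehyde with a sulfonyl hydrazide to the (E)-N-tosylhydrazone; no acid is added, so the silyl ether should survive, and the ester does not react with the hydrazide under these conditions.

**Step 6**
Reactants: 9 methyl 2-methoxy-4-[2-methyl-2-(trimethylsilyloxy)propoxy]-3-{(E)-[2-(4-methylbenzenesulfonyl)hydrazinylidene]methyl}benzoate
Product: 11 methyl (2S)-4-methoxy-2-[2-(trimethylsilyloxy)propan-2-yl]-2,3-dihydro-1-benzofuran-5-carboxylate, via aryldiazomethane 10 (not isolated)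
Conditions: chiral D2-symmetric amidoporphyrin Co(II) complex (ChenPhyrin or bridged HuPhyrin type, 2–5 mol%), Cs2CO3 (2 equiv), 1,4-dioxane, 40–60 °C, Ar
Reagents that add atoms: none
Why: Carbonate deprotonates the hydrazone, which loses sulfinate (Bamford–Stevens) to release aryldiazomethane 10 slowly, so that its concentration stays low and dimerisation is suppressed. The Co(II) metalloradical captures 10 and expels N2 to give an α-cobalt(III) benzyl radical at C3. This radical abstracts a hydrogen from the O–CH2 group through a six-membered transition state (1,5-hydrogen atom transfer), and the resulting α-aryloxy radical at C2 attacks C3 with homolytic cleavage of the C–Co bond, forming C2–C3 and returning Co(II). The closest known reaction type is the cobalt(II)-porphyrin-catalysed enantioselective radical 1,5-C–H alkylation with aldehyde tosylhydrazones as diazo sources, which gives 2-substituted five-membered cyclic ethers and indolines. The dihydrofuran ring closes in a 5-exo-tet radical substitution. The C2 stereocentre is controlled by the chiral cavity of the porphyrin, whose amide walls and hydrogen-bond donors hold the substrate during abstraction and decide the face at which the C2 radical couples. The step needs site selectivity for O–CH2 over the O–CH3 on the other side of the carbene carbon: the secondary α-aryloxy C–H bond is weaker and gives the more stabilised radical, the singly flanked ether can lie in the ring plane next to the radical while the doubly flanked methoxy group is twisted out of it, and ortho-methoxyaryl carbene radicals are known to live long enough for intermolecular cyclopropanation. Ester, silyl ether and aryl ethers are spectators to the radical and the base.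

**Step 7**
Reactants: 11 methyl (2S)-4-methoxy-2-[2-(trimethylsilyloxy)propan-2-yl]-2,3-dihydro-1-benzofuran-5-carboxylate
Product: 12 {(2S)-4-methoxy-2-[2-(trimethylsilyloxy)propan-2-yl]-2,3-dihydro-1-benzofuran-5-yl}methanol
Conditions: DIBAL-H (2.5 equiv), CH2Cl2, −78 → 0 °C; Rochelle salt work-up
Reagents that add atoms: none
Why: Hydride reduction of an aryl ester to the benzylic alcohol; silyl and aryl ethers are inert, the neutral work-up spares the acid-sensitive electron-rich benzylic alcohol, and C2 is untouched.

**Step 8**
Reactants: 12 {(2S)-4-methoxy-2-[2-(trimethylsilyloxy)propan-2-yl]-2,3-dihydro-1-benzofuran-5-yl}methanol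
Product: 13 (2S)-4-methoxy-2-[2-(trimethylsilyloxy)propan-2-yl]-2,3-dihydro-1-benzofuran-5-carbaldehyde
Conditions: activated MnO2 (excess), CH2Cl2, rt
Reagents that add atoms: none
Why: Manganese dioxide oxidation selective for benzylic alcohols; it stops at the aldehyde and is neutral, so the silyl ether stays.

**Step 9**
Reactants: 14 1-(4-hydroxyphenyl)ethan-1-one
Product: 15 1-[4-(methoxymethoxy)phenyl]ethan-1-one
Conditions: MOMCl, iPr2NEt, CH2Cl2, 0 °C → rt
Reagents that add atoms: chloromethyl methyl ether, COCCl
Why: Acetal protection of the phenol; without it the phenoxide would lower the acidity of the methyl ketone in step 10.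

**Step 10**
Reactants: 13 (2S)-4-methoxy-2-[2-(trimethylsilyloxy)propan-2-yl]-2,3-dihydro-1-benzofuran-5-carbaldehyde; 15 1-[4-(methoxymethoxy)phenyl]ethan-1-one
Product: 17 (2E)-3-{(2S)-4-methoxy-2-[2-(trimethylsilyloxy)propan-2-yl]-2,3-dihydro-1-benzofuran-5-yl}-1-[4-(methoxymethoxy)phenyl]prop-2-en-1-one, via aldol adduct 16 (not isolated)
Conditions: Ba(OH)2·8H2O, MeOH, 40 °C, dark
Reagents that add atoms: none
Why: Claisen–Schmidt condensation; the enolate of 15 adds to the non-enolisable aldehyde 13 to give 16, and E1cB loss of water gives the conjugated (E)-enone; C2 has no acidifying neighbour and is not epimerised, and any partial loss of the silyl group is harmless because step 11 removes it.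

**Step 11**
Reactants: 17 (2E)-3-{(2S)-4-methoxy-2-[2-(trimethylsilyloxy)propan-2-yl]-2,3-dihydro-1-benzofuran-5-yl}-1-[4-(methoxymethoxy)phenyl]prop-2-en-1-one
Product: 18 (2E)-1-(4-hydroxyphenyl)-3-[(2S)-2-(2-hydroxypropan-2-yl)-4-methoxy-2,3-dihydro-1-benzofuran-5-yl]prop-2-en-1-one
Conditions: HCl (ca. 1 M) in MeOH, rt → 40 °C, dark
Reagents that add atoms: none
Why: Acid-catalysed methanolysis of the methoxymethyl acetal and the trimethylsilyl ether in one operation; the tertiary alcohol is β to the ring oxygen, which disfavours ionisation, and the ring bearing the enone has no free ortho hydroxyl that could cyclise onto it.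

## Compound list

1 | methyl 2,4-dihydroxybenzoate | COC(=O)c1ccc(O)cc1O | starting material
2 | 2,2-dimethyloxirane | CC1(C)CO1 | starting material
3 | methyl 2-hydroxy-4-(2-hydroxy-2-methylpropoxy)benzoate | COC(=O)c1ccc(OCC(C)(C)O)cc1O | intermediate
4 | methyl 2-hydroxy-3-(hydroxymethyl)-4-(2-hydroxy-2-methylpropoxy)benzoate | COC(=O)c1ccc(OCC(C)(C)O)c(CO)c1O | intermediate (not isolated)
5 | methyl 3-formyl-2-hydroxy-4-(2-hydroxy-2-methylpropoxy)benzoate | COC(=O)c1ccc(OCC(C)(C)O)c(C=O)c1O | intermediate
6 | methyl 3-formyl-4-(2-hydroxy-2-methylpropoxy)-2-methoxybenzoate | COC(=O)c1ccc(OCC(C)(C)O)c(C=O)c1OC | intermediate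
7 | methyl 3-formyl-2-methoxy-4-[2-methyl-2-(trimethylsilyloxy)propoxy]benzoate | COC(=O)c1ccc(OCC(C)(C)O[Si](C)(C)C)c(C=O)c1OC | intermediate
8 | 4-methylbenzenesulfonohydrazide | Cc1ccc(S(=O)(=O)NN)cc1 | starting material
9 | methyl 2-methoxy-4-[2-methyl-2-(trimethylsilyloxy)propoxy]-3-{(E)-[2-(4-methylbenzenesulfonyl)hydrazinylidene]methyl}benzoate | COC(=O)c1ccc(OCC(C)(C)O[Si](C)(C)C)c(/C=N/NS(=O)(=O)c2ccc(C)cc2)c1OC | intermediate
10 | methyl 3-(diazomethyl)-2-methoxy-4-[2-methyl-2-(trimethylsilyloxy)propoxy]benzoate | COC(=O)c1ccc(OCC(C)(C)O[Si](C)(C)C)c(C=[N+]=[N-])c1OC | intermediate (not isolated)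
11 | methyl (2S)-4-methoxy-2-[2-(trimethylsilyloxy)propan-2-yl]-2,3-dihydro-1-benzofuran-5-carboxylate | COC(=O)c1ccc2c(c1OC)C[C@@H](C(C)(C)O[Si](C)(C)C)O2 | intermediate
12 | {(2S)-4-methoxy-2-[2-(trimethylsilyloxy)propan-2-yl]-2,3-dihydro-1-benzofuran-5-yl}methanol | COc1c(CO)ccc2c1C[C@@H](C(C)(C)O[Si](C)(C)C)O2 | intermediate
13 | (2S)-4-methoxy-2-[2-(trimethylsilyloxy)propan-2-yl]-2,3-dihydro-1-benzofuran-5-carbaldehyde | COc1c(C=O)ccc2c1C[C@@H](C(C)(C)O[Si](C)(C)C)O2 | intermediate
14 | 1-(4-hydroxyphenyl)ethan-1-one | CC(=O)c1ccc(O)cc1 | starting material
15 | 1-[4-(methoxymethoxy)phenyl]ethan-1-one | CC(=O)c1ccc(OCOC)cc1 | intermediate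
16 | 3-hydroxy-3-{(2S)-4-methoxy-2-[2-(trimethylsilyloxy)propan-2-yl]-2,3-dihydro-1-benzofuran-5-yl}-1-[4-(methoxymethoxy)phenyl]propan-1-one (both epimers at the carbinol carbon) | COc1c(C(O)CC(=O)c2ccc(OCOC)cc2)ccc2c1C[C@@H](C(C)(C)O[Si](C)(C)C)O2 | intermediate (not isolated)
17 | (2E)-3-{(2S)-4-methoxy-2-[2-(trimethylsilyloxy)propan-2-yl]-2,3-dihydro-1-benzofuran-5-yl}-1-[4-(methoxymethoxy)phenyl]prop-2-en-1-one | COc1c(/C=C/C(=O)c2ccc(OCOC)cc2)ccc2c1C[C@@H](C(C)(C)O[Si](C)(C)C)O2 | intermediate
18 | (2E)-1-(4-hydroxyphenyl)-3-[(2S)-2-(2-hydroxypropan-2-yl)-4-methoxy-2,3-dihydro-1-benzofuran-5-yl]prop-2-en-1-one | COc1c(/C=C/C(=O)c2ccc(O)cc2)ccc2c1C[C@@H](C(C)(C)O)O2 | target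

## Step count and risks

Total: 11 steps. Longest linear sequence: 10 steps (steps 1–8, 10, 11); step 9 is a one-step side branch.

**Step 6 (key step).** The most likely failure is that hydrogen abstraction at the O–CH2 group is too slow. An aryl ether oxygen activates less than an alkyl ether oxygen, and the adjacent fully substituted carbon hinders both the abstraction and the ring-closing substitution. The carbene radical would then be diverted into dimerisation or azine formation, or into abstraction from the methoxy group, and the hindered C2 radical might couple with poor facial selectivity.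

Fallback (sets out from 1, returns at 11): ring and stereocentre are made by asymmetric epoxidation and phenoxide opening.
- 1 is O-alkylated at the 4-hydroxyl with 3-chloro-3-methylbut-1-yne (K2CO3, KI, CuI, acetone) to give methyl 2-hydroxy-4-[(2-methylbut-3-yn-2-yl)oxy]benzoate F1.
- Lindlar semi-hydrogenation gives methyl 2-hydroxy-4-[(2-methylbut-3-en-2-yl)oxy]benzoate F2.
- Aromatic Claisen rearrangement (PhNEt2, about 180 °C), steered to the position between the oxygens by the bond fixation of the chelated salicylate, gives methyl 2,4-dihydroxy-3-(3-methylbut-2-en-1-yl)benzoate F3.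
- Silylation of the non-chelated 4-hydroxyl (TIPSCl, imidazole) gives methyl 2-hydroxy-3-(3-methylbut-2-en-1-yl)-4-[(triisopropylsilyl)oxy]benzoate F4.
- Methylation (MeI, K2CO3, acetone) gives methyl 2-methoxy-3-(3-methylbut-2-en-1-yl)-4-[(triisopropylsilyl)oxy]benzoate F5.
- Shi epoxidation with the D-fructose-derived ketone (Oxone, buffered MeCN/dimethoxymethane, 0 °C) is expected from the spiro transition-state model to give methyl 3-{[(2R)-3,3-dimethyloxiran-2-yl]methyl}-2-methoxy-4-[(triisopropylsilyl)oxy]benzoate F6.
- TBAF in THF frees the phenoxide, which opens the epoxide 5-exo-tet at the secondary carbon with inversion to give methyl (2S)-2-(2-hydroxypropan-2-yl)-4-methoxy-2,3-dihydro-1-benzofuran-5-carboxylate F7.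
- Silylation as in step 4 gives 11.

**Step 2.** The phenol is a chelated salicylate deactivated by the ester, so the formylation may stop at low conversion, and prolonged heating with excess formaldehyde invites O-methoxymethylation of the phenol and the tertiary alcohol.

Fallback (sets out from 1, returns at 5): the order is reversed. The more electron-rich free resorcinol 1 is formylated between its two hydroxyls under Duff conditions (hexamethylenetetramine, AcOH, 100 °C, then hot aqueous HCl) to give methyl 3-formyl-2,4-dihydroxybenzoate F8. The 4-hydroxyl of F8, which is para to the ester and not held between two carbonyl groups, is then alkylated with 2 (K2CO3, DMF, 85 °C) to give 5.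

**Step 10.** Aldehyde 13 is electron-rich (O1 is para and the methoxy group ortho to the formyl group), so addition may be slow and reversible, and part of the silyl ether may be lost during a long reaction in basic methanol.

Fallback (sets out from 13 and 15, returns at 17): a directed aldol reaction followed by a separate elimination. The lithium enolate of 15 (LiHMDS, THF, −78 °C) adds to 13, and the aldol 16 is isolated. Treatment with MsCl and Et3N in CH2Cl2 (0 °C → rt) gives 1-{(2S)-4-methoxy-2-[2-(trimethylsilyloxy)propan-2-yl]-2,3-dihydro-1-benzofuran-5-yl}-3-[4-(methoxymethoxy)phenyl]-3-oxopropyl methanesulfonate F9, which eliminates in the same flask to give 17.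

**Step 11.** Acid may do more than deprotect: ionisation and dehydration of the tertiary alcohol, addition of methanol to the enone, or E/Z isomerisation on long exposure.

Fallback (sets out from 13 and 14, returns at 18): the acetal is avoided altogether. Unprotected 14 is condensed with 13 as its dianion (excess KOH, EtOH, rt → 50 °C) to give (2E)-1-(4-hydroxyphenyl)-3-{(2S)-4-methoxy-2-[2-(trimethylsilyloxy)propan-2-yl]-2,3-dihydro-1-benzofuran-5-yl}prop-2-en-1-one F10, and the silyl ether is removed with acetic-acid-buffered TBAF in THF to give 18.

## Further compounds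

F1 | step 6 | methyl 2-hydroxy-4-[(2-methylbut-3-yn-2-yl)oxy]benzoate | COC(=O)c1ccc(OC(C)(C)C#C)cc1O
F2 | step 6 | methyl 2-hydroxy-4-[(2-methylbut-3-en-2-yl)oxy]benzoate | COC(=O)c1ccc(OC(C)(C)C=C)cc1O
F3 | step 6 | methyl 2,4-dihydroxy-3-(3-methylbut-2-en-1-yl)benzoate | COC(=O)c1ccc(O)c(CC=C(C)C)c1O
F4 | step 6 | methyl 2-hydroxy-3-(3-methylbut-2-en-1-yl)-4-[(triisopropylsilyl)oxy]benzoate | COC(=O)c1ccc(O[Si](C(C)C)(C(C)C)C(C)C)c(CC=C(C)C)c1O
F5 | step 6 | methyl 2-methoxy-3-(3-methylbut-2-en-1-yl)-4-[(triisopropylsilyl)oxy]benzoate | COC(=O)c1ccc(O[Si](C(C)C)(C(C)C)C(C)C)c(CC=C(C)C)c1OC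
F6 | step 6 | methyl 3-{[(2R)-3,3-dimethyloxiran-2-yl]methyl}-2-methoxy-4-[(triisopropylsilyl)oxy]benzoate | COC(=O)c1ccc(O[Si](C(C)C)(C(C)C)C(C)C)c(C[C@H]2OC2(C)C)c1OC
F7 | step 6 | methyl (2S)-2-(2-hydroxypropan-2-yl)-4-methoxy-2,3-dihydro-1-benzofuran-5-carboxylate | COC(=O)c1ccc2c(c1OC)C[C@@H](C(C)(C)O)O2
F8 | step 2 | methyl 3-formyl-2,4-dihydroxybenzoate | COC(=O)c1ccc(O)c(C=O)c1O
F9 | step 10 | 1-{(2S)-4-methoxy-2-[2-(trimethylsilyloxy)propan-2-yl]-2,3-dihydro-1-benzofuran-5-yl}-3-[4-(methoxymethoxy)phenyl]-3-oxopropyl methanesulfonate (both epimers at the sulfonate carbon) | COc1c(C(CC(=O)c2ccc(OCOC)cc2)OS(C)(=O)=O)ccc2c1C[C@@H](C(C)(C)O[Si](C)(C)C)O2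
F10 | step 11 | (2E)-1-(4-hydroxyphenyl)-3-{(2S)-4-methoxy-2-[2-(trimethylsilyloxy)propan-2-yl]-2,3-dihydro-1-benzofuran-5-yl}prop-2-en-1-one | COc1c(/C=C/C(=O)c2ccc(O)cc2)ccc2c1C[C@@H](C(C)(C)O[Si](C)(C)C)O2
A1 | alternative 1 | methyl 2,4-dihydroxy-3-(3-methylbut-2-en-1-yl)benzoate | COC(=O)c1ccc(O)c(CC=C(C)C)c1O
A2 | alternative 1 | 1-methoxy-2-(3-methylbut-2-en-1-yl)-1,3-bis(trimethylsilyloxy)buta-1,3-diene (enol ether geometry not defined) | COC(O[Si](C)(C)C)=C(CC=C(C)C)C(=C)O[Si](C)(C)C
A3 | alternative 1 | methyl propiolate | C#CC(=O)OC
A4 | alternative 2 | (2S)-2-(prop-1-en-2-yl)-3,5,6,7-tetrahydro-1-benzofuran-4(2H)-one | O=C1CCCC2=C1C[C@@H](C(C)=C)O2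
A5 | alternative 2 | cyclohexane-1,3-dione | O=C1CCCC(=O)C1
A6 | alternative 2 | (2E)-2-methylbut-2-ene-1,4-diyl dimethyl biscarbonate | COC(=O)OC/C=C(\C)COC(=O)OC
A7 | alternative 3 | methyl (2S)-4-methoxy-2-[2-(triethylsilyloxy)propan-2-yl]-2,3-dihydro-1-benzofuran-5-carboxylate | COC(=O)c1ccc2c(c1OC)C[C@@H](C(C)(C)O[Si](CC)(CC)CC)O2
A8 | alternative 3 | methyl 6-{[(4S)-1-methoxy-5-methyl-5-(triethylsilyloxy)hex-1-yn-4-yl]oxy}pyridazine-3-carboxylate | COC(=O)c1ccc(O[C@@H](CC#COC)C(C)(C)O[Si](CC)(CC)CC)nn1
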